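The maleic anhydride (furan-2,5-dione) ring is cut at both C(=O)–C(sp2) bonds. Its two carbonyl carbons are at the oxidation level of CO2 and sit cis on the ring C=C that carries the methyl group and the C16 chain, so the ring is the sum of an internal methyl alkyne and two molecules of CO2. A nickel-catalysed reductive double carboxylation joins these three components in one operation, and the cis-dicarboxylate closes to the anhydride on acidification. The precursor, (S)-nonadec-17-yn-2-yl acetate, is acyclic and comes in two steps from 1,13-dibromotridecane, 1-propynyllithium and (S)-propylene oxide, which supplies the stereocentre.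

Key step: step 3

Assumption: 1,13-dibromotridecane and solid 1-propynyllithium are taken as catalogue compounds; no bond at the stereocentre is broken anywhere in the route, so the (S) configuration of the target is that of (S)-propylene oxide.

Step 1
Reactants: 1 1,13-dibromotridecane; 2 1-propynyllithium
Product: 3 16-bromohexadec-2-yne
Conditions: 1 (3 equiv), 2 (1 equiv), THF/DMPU, 0 °C → rt; excess 1 recovered
Reagents that add atoms: none
Why: SN2 alkylation of a lithium acetylide by a primary alkyl bromide in a dipolar aprotic cosolvent should give the mono-alkynylated bromide, the threefold excess of the dibromide holding double substitution down.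

Step 2
Reactants: 3 16-bromohexadec-2-yne; 4 (S)-propylene oxide
Product: 7 (S)-nonadec-17-yn-2-yl acetate, via Grignard reagent 5 (not isolated), via bromomagnesium alkoxide 6 (not isolated)
Conditions: Mg, THF, reflux; CuI (10 mol %), 4 (1.5 equiv), −30 → 0 °C; then Ac2O, DMAP (cat.), 0 °C → rt
Reagents that add atoms: acetic anhydride, CC(=O)OC(C)=O
Why: Grignard formation followed by copper-catalysed SN2 opening of the terminal epoxide at its unsubstituted CH2 and O-acylation of the magnesium alkoxide in the flask should give 7, whose (S) centre is that of 4 because its C–O bond is never broken.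

Step 3
Reactants: 7 (S)-nonadec-17-yn-2-yl acetate
Product: 9 (S)-16-(4-methyl-2,5-dioxo-2,5-dihydrofuran-3-yl)hexadecan-2-yl acetate, via maleic diacid 8 (not isolated)
Conditions: Ni(acac)2(bpy) (10 mol %), Zn powder (3 equiv), MgBr2 (3 equiv), MS 3 Å, CO2 (1 atm), DMF, rt; then 1 M HCl, EtOAc, azeotropic drying with toluene
Reagents that add atoms: carbon dioxide, O=C=O (two molecules)
Why: Zinc reduces divalent nickel to zerovalent nickel, which couples the triple bond of 7 with one CO2 by oxidative cyclisation to a five-membered oxanickelacyclopentenone (first C–C bond); MgBr2 activates this nickelalactone, zinc reduces the alkenylnickel, and a second CO2 inserts into the Ni–C(sp2) bond (second C–C bond) to give the cis-dicarboxylate. The closest known reaction type is the nickel-catalysed reductive double carboxylation of internal alkynes with CO2, zinc and MgBr2 to maleic anhydrides. The furandione ring closes on acidification, when diacid 8 loses water by 5-exo-trig attack of one carboxyl oxygen on the other carboxyl carbon, as tetrasubstituted maleic acids do spontaneously. No stereocentre is formed; the cis relation of the two carboxyl carbons is fixed by syn addition through the metallacycle, and the remote (S)-acetoxy centre is not touched. The step needs double rather than single carboxylation (protonation of the nickelacycle would give an acrylic acid) and tolerance of the ester: dry DMF with molecular sieves, the absence of any O–H group in 7 and room temperature should secure both, and regiochemistry is no issue because both alkyne carbons are carboxylated.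

Compound list
1 | 1,13-dibromotridecane | BrCCCCCCCCCCCCCBr | starting material
2 | 1-propynyllithium | [Li]C#CC | starting material
3 | 16-bromohexadec-2-yne | CC#CCCCCCCCCCCCCCBr | intermediate
4 | (S)-propylene oxide, (S)-2-methyloxirane | C[C@H]1CO1 | starting material
5 | hexadec-14-yn-1-ylmagnesium bromide (not isolated) | CC#CCCCCCCCCCCCCC[Mg]Br | intermediate
6 | bromomagnesium (S)-nonadec-17-yn-2-olate (not isolated) | CC#CCCCCCCCCCCCCCC[C@H](C)O[Mg]Br | intermediate
7 | (S)-nonadec-17-yn-2-yl acetate | CC#CCCCCCCCCCCCCCC[C@H](C)OC(C)=O | intermediate
8 | (Z)-2-[(15S)-15-acetoxyhexadecyl]-3-methylbut-2-enedioic acid (not isolated) | CC(=O)O[C@@H](C)CCCCCCCCCCCCCC/C(C(=O)O)=C(\C)C(=O)O | intermediate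
9 | (S)-16-(4-methyl-2,5-dioxo-2,5-dihydrofuran-3-yl)hexadecan-2-yl acetate | CC(=O)O[C@@H](C)CCCCCCCCCCCCCCC1=C(C)C(=O)OC1=O | target

Total step count: 3
Longest linear sequence: 3 steps (1 → 3 → 7 → 9)

Steps most likely to fail

Step 3. Protonation of the nickelacycle may outrun the second CO2 insertion (mono-carboxylation), the unactivated dialkyl alkyne may turn over slowly, and the acetate may be partly cleaved by MgBr2 and the acidic work-up. The fallback is a radical route that sets out from 7 and comes back at 9. The triple bond of 7 is cleaved oxidatively (RuCl3 cat., NaIO4, CCl4/MeCN/H2O) to (S)-16-acetoxyheptadecanoic acid F1. The acid is coupled with N-hydroxypyridine-2-thione (DCC, CH2Cl2, dark) to the thiohydroxamate ester, 2-thioxopyridin-1(2H)-yl (S)-16-acetoxyheptadecanoate F2. Visible-light photolysis of F2 in the presence of excess citraconic anhydride (Barton decarboxylation, addition of the 15-acetoxyhexadecyl radical to the unsubstituted alkene carbon, transfer of the 2-pyridylthio group) should give the pyridylthio succinic anhydride, (S)-16-[4-methyl-2,5-dioxo-4-(pyridin-2-ylsulfanyl)oxolan-3-yl]hexadecan-2-yl acetate F3. Oxidation with mCPBA (CH2Cl2, 0 °C) to the sulfoxide, (S)-16-[4-methyl-2,5-dioxo-4-(pyridin-2-ylsulfinyl)oxolan-3-yl]hexadecan-2-yl acetate F4, and its syn-elimination on warming should give 9.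

Step 1. Both ends of the dibromide may be alkylated (statistical double substitution), elimination by the basic acetylide may compete, and the bromoalkyne may be hard to separate from the recovered dibromide. The fallback is an alkyne-migration route that sets out from 4, replaces steps 1 and 2, and comes back at 7. Lithium pentadec-1-ynide (from commercial 1-pentadecyne, n-BuLi, BF3·OEt2, THF, −78 °C) opens 4 at its CH2 to give (S)-octadec-4-yn-2-ol F5. The alkyne zipper reaction (KH, 1,3-diaminopropane, rt) moves the triple bond to the chain end without touching the carbinol centre, giving (S)-octadec-17-yn-2-ol F6. C-methylation of the alkoxide–acetylide dianion (n-BuLi 2.1 equiv, MeI, THF, −78 °C → rt) gives (S)-nonadec-17-yn-2-ol F7, and acetylation (Ac2O, pyridine, DMAP) gives 7.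

Step 2. Wurtz-type homocoupling may occur while the Grignard reagent forms, magnesium bromide may open the epoxide to a bromohydrin faster than the organocopper species alkylates it, and acetylation of the magnesium alkoxide in the flask may stay incomplete. The fallback sets the stereocentre by asymmetric reduction instead; it sets out from 3 and comes back at 7. Alkylation of ethyl acetoacetate with 3 (NaOEt, EtOH, NaI cat., reflux) gives ethyl 2-acetyloctadec-16-ynoate F8. Ketonic hydrolysis and decarboxylation (aq. NaOH, then H2SO4, heat) give nonadec-17-yn-2-one F9. Reduction with a Prelog-selective alcohol dehydrogenase (ADH-A from Rhodococcus ruber, NADH cat., 2-propanol/buffer, 30 °C), which delivers hydride to the re face of methyl ketones, should give the same alcohol as in the fallback to step 1, (S)-nonadec-17-yn-2-ol F7. Acetylation (Ac2O, pyridine, DMAP) gives 7.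

Further compounds
F1 | step 3 | (S)-16-acetoxyheptadecanoic acid | CC(=O)O[C@@H](C)CCCCCCCCCCCCCCC(=O)O
F2 | step 3 | 2-thioxopyridin-1(2H)-yl (S)-16-acetoxyheptadecanoate | CC(=O)O[C@@H](C)CCCCCCCCCCCCCCC(=O)ON1C=CC=CC1=S
F3 | step 3 | (S)-16-[4-methyl-2,5-dioxo-4-(pyridin-2-ylsulfanyl)oxolan-3-yl]hexadecan-2-yl acetate (mixture of ring diastereomers) | CC(=O)O[C@@H](C)CCCCCCCCCCCCCCC1C(=O)OC(=O)C1(C)Sc2ccccn2
F4 | step 3 | (S)-16-[4-methyl-2,5-dioxo-4-(pyridin-2-ylsulfinyl)oxolan-3-yl]hexadecan-2-yl acetate (mixture of diastereomers) | CC(=O)O[C@@H](C)CCCCCCCCCCCCCCC1C(=O)OC(=O)C1(C)S(=O)c2ccccn2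
F5 | step 1 | (S)-octadec-4-yn-2-ol | C[C@H](O)CC#CCCCCCCCCCCCCC
F6 | step 1 | (S)-octadec-17-yn-2-ol | C[C@H](O)CCCCCCCCCCCCCCC#C
F7 | step 1 | (S)-nonadec-17-yn-2-ol | C[C@H](O)CCCCCCCCCCCCCCC#CC
F8 | step 2 | ethyl 2-acetyloctadec-16-ynoate | CC#CCCCCCCCCCCCCCCC(C(C)=O)C(=O)OCC
F9 | step 2 | nonadec-17-yn-2-one | CC#CCCCCCCCCCCCCCCCC(C)=O
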